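**Plan**

1. Ring D is cut first at C8–CH2 and C9–CH2: Diels–Alder reaction of myrcene with the C8=C9 bond of hydroxyquinone 27, which goes back to a dimethoxyarene.
2. The five-membered ring B is cut at C6–C8: Wolff ring contraction of the six-membered 6-diazo-7-ketone 21, whose ring comes from C7–C8 (Friedel–Crafts acylation) and C5–C6 (alkynylation, Meyer–Schuster rearrangement).
3. Ring A is cut at C1–C10 and C3–C4 together, giving the acyclic ketone 9 and a three-carbon 1,3-dielectrophile; 9 comes from a C9–C10 cut (ketone α-arylation).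
4. Enabling feature: C5 is carried as a ketone carbonyl whose two α-carbons are C10 (benzylic CH bearing the C20 methyl and ring C) and C4 (the isopropyl methine). The C1–C2–C3 unit bridges these 1,3-related α-positions, closing ring A and making both quaternary carbons.
5. Forward order: ring C (arene) → ring A → six-membered ring B → contraction to the five-membered ring B → quinone → ring D.
6. Stereochemistry: C10 from the chiral phase-transfer catalyst in the key step; C5 by hydrogenation anti to C20; C6 by equilibration; C8 and C9 by Diels–Alder attack anti to C20.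

Key step: step 5

Remark: abietane numbering is used (ring A = C1–C5 and C10; C20 = methyl on C10, whose face is called β; C7 = formyl carbon; ring C = C8, C9, C11–C14); the formyl-bearing C6 is epimerisable and is taken to rest in the configuration of the target (formyl α, trans to the C5–C4 bond).

**Route**

Step 1
Reactants: 1 1,3-dimethoxybenzene; 2 acetone
Product: 4 2-(2,6-dimethoxyphenyl)propan-2-ol, via 2,6-dimethoxyphenyllithium 3 (not isolated)
Conditions: n-BuLi, THF, 0 °C to rt; then 2, −78 °C to rt; H2O work-up
Reagents that add atoms: none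
Why: Directed ortho-metalation removes the C–H flanked by both methoxy groups and the aryllithium adds to acetone (1,2-addition), which places the carbons of the future C13 isopropyl group between the two oxygens.

Step 2
Reactants: 4 2-(2,6-dimethoxyphenyl)propan-2-ol
Product: 5 2-isopropyl-1,3-dimethoxybenzene
Conditions: Et3SiH, CF3CO2H, CH2Cl2, 0 °C to rt
Reagents that add atoms: none
Why: Ionic hydrogenation: the tertiary benzylic alcohol ionises in CF3CO2H to a cation stabilised by two ortho methoxy groups and is reduced by hydride transfer from the silane.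

Step 3
Reactants: 5 2-isopropyl-1,3-dimethoxybenzene
Product: 7 5-bromo-2-isopropyl-1,3-dimethoxybenzene, via arylboronate 6 (not isolated)
Conditions: [Ir(OMe)(cod)]2 (1.5 mol%), 4,4′-di-tert-butyl-2,2′-bipyridine, B2pin2, THF, 80 °C; then CuBr2, MeOH/H2O, 80 °C
Reagents that add atoms: bis(pinacolato)diboron, CC1(C)OB(OC1(C)C)B1OC(C)(C)C(C)(C)O1 (boryl group of 6 only); copper dibromide, Br[Cu]Br (bromine of 7)
Why: Sterically controlled iridium-catalysed C–H borylation reaches only the C–H without an ortho substituent (para to isopropyl, the future C9), and copper-mediated bromodeboronation converts the boronate into the bromide in the same pot.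

Step 4
Reactants: 7 5-bromo-2-isopropyl-1,3-dimethoxybenzene; 8 2-methylpentan-3-one
Product: 9 rac-2-(3,5-dimethoxy-4-isopropylphenyl)-4-methylpentan-3-one
Conditions: Pd(OAc)2 (2 mol%), Xantphos, NaOt-Bu, 8 (2 equiv), toluene, 70 °C
Reagents that add atoms: none
Why: Palladium-catalysed ketone α-arylation takes place at the less hindered methylene of 8 and stops after one arylation because the product enolate is tetrasubstituted; it forms the C9–C10 bond, and the stereocentre of racemic 9 is erased in step 5.

Step 5
Reactants: 9 rac-2-(3,5-dimethoxy-4-isopropylphenyl)-4-methylpentan-3-one; 10 1-chloro-3-iodopropane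
Product: 12 (R)-2-(3,5-dimethoxy-4-isopropylphenyl)-2,6,6-trimethylcyclohexan-1-one, via chloro ketone 11 (not isolated)
Conditions: chiral C2-symmetric N-spiro binaphthyl quaternary ammonium bromide with 3,3′-bis(3,4,5-trifluorophenyl) groups (2 mol%, the antipode that leads to (R)-11), 10 (1.2 equiv), CsOH·H2O, toluene, −20 °C; then KOt-Bu (3 equiv), THF, 0 °C to rt, one pot
Reagents that add atoms: none
Why: Proposed new method: Hydroxide removes the benzylic α-proton at C10 of 9 (far more acidic than the isopropyl methine at C4); the tetrasubstituted enolate, held in one geometry by allylic strain, travels as a tight ion pair with the chiral ammonium cation and is C-alkylated at the iodide end of 10 (SN2), which forms C1–C10. The new C10 stereocentre, the only one formed, is controlled by the catalyst, whose binaphthyl walls leave one enolate face open, and the catalyst antipode is chosen so that (R)-11 results. Because C10 is now quaternary, KOt-Bu can enolise only towards C4, and this fully substituted enolate displaces chloride in a 6-(enolendo)-exo-tet C-alkylation that forms C3–C4, the gem-dimethyl quaternary carbon, and closes ring A. The closest known reaction types are the asymmetric phase-transfer alkylation of cyclic α-aryl ketones to α-quaternary ketones and the cyclisation of ω-halo ketone enolates to 2,2,6,6-tetrasubstituted cyclohexanones; their union in one pot on an acyclic α-aryl ketone with an unactivated 1,3-dihalide is the new element. The step needs site selectivity (C10 before C4, iodide before chloride), C- over O-alkylation and enantioface selectivity, which are secured by the acidity gap between the two α-positions, the leaving-group gap in 10, the six-membered enolendo geometry that lets the enolate carbon reach the C–Cl σ* orbital, and the chiral ion pair.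

Step 6
Reactants: 12 (R)-2-(3,5-dimethoxy-4-isopropylphenyl)-2,6,6-trimethylcyclohexan-1-one; 13 ethoxyacetylene
Product: 15 ethyl 2-[(2R)-2-(3,5-dimethoxy-4-isopropylphenyl)-2,6,6-trimethylcyclohexylidene]acetate (E/Z mixture), via ethoxyethynyl carbinol 14 (not isolated)
Conditions: 13, n-BuLi, THF, −78 °C; then 12, −78 to 0 °C; then 10% aq. H2SO4, THF, rt
Reagents that add atoms: none
Why: Lithium ethoxyacetylide is a small linear nucleophile that adds to the non-enolisable ketone (as lithium acetylides do to 2,2,6,6-tetrasubstituted cyclohexanones), and dilute acid then triggers the Meyer–Schuster rearrangement through an oxygen-stabilised allenyl cation to the α,β-unsaturated ester, the Rupe pathway being closed because C4 and C10 carry no hydrogen.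

Step 7
Reactants: 15 ethyl 2-[(2R)-2-(3,5-dimethoxy-4-isopropylphenyl)-2,6,6-trimethylcyclohexylidene]acetate
Product: 16 2-[(2R)-2-(3,5-dimethoxy-4-isopropylphenyl)-2,6,6-trimethylcyclohexylidene]acetic acid (E/Z mixture)
Conditions: LiOH, THF/MeOH/H2O, 60 °C; then 1 M HCl
Reagents that add atoms: lithium hydroxide, [Li+].[OH-] (hydroxyl oxygen of 16)
Why: Saponification of an unhindered conjugated ester.

Step 8
Reactants: 16 2-[(2R)-2-(3,5-dimethoxy-4-isopropylphenyl)-2,6,6-trimethylcyclohexylidene]acetic acid
Product: 18 12,14-dimethoxyabieta-5,8,11,13-tetraen-7-one (C10 as in 12), via mixed anhydride 17 (not isolated)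
Conditions: (CF3CO)2O, CF3CO2H, CH2Cl2, 0 °C to rt
Reagents that add atoms: trifluoroacetic anhydride, O=C(OC(=O)C(F)(F)F)C(F)(F)F (trifluoroacetyl group of 17 only)
Why: Intramolecular Friedel–Crafts acylation through the mixed anhydride: C7 attacks the aryl position ortho to one and para to the other methoxy group (the two ortho positions are equivalent, the one attacked becomes C8) and closes the six-membered ring B, and both alkene isomers converge because the unsaturated acylium ion rotates through its vinylketene-type resonance form.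

Step 9
Reactants: 18 12,14-dimethoxyabieta-5,8,11,13-tetraen-7-one
Product: 19 12,14-dimethoxy-5α-abieta-8,11,13-trien-7-one (trans A/B)
Conditions: H2 (1–3 atm), Pd/C, EtOAc, rt
Reagents that add atoms: none
Why: Heterogeneous hydrogenation of the conjugated Δ5 enone delivers hydrogen from the α face, away from the axial C20 and 4β methyl groups, which sets C5 as 5α-H (trans ring fusion), as is usual for Δ5-7-oxo tricyclic diterpenoids.

Step 10
Reactants: 19 12,14-dimethoxy-5α-abieta-8,11,13-trien-7-one
Product: 21 6-diazo-12,14-dimethoxy-5α-abieta-8,11,13-trien-7-one, via trifluoroacetyl ketone 20 (not isolated)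
Conditions: LiN(SiMe3)2, THF, −78 °C; CF3CO2CH2CF3; then MeSO2N3, Et3N, H2O, MeCN, rt
Reagents that add atoms: 2,2,2-trifluoroethyl trifluoroacetate, O=C(OCC(F)(F)F)C(F)(F)F (trifluoroacetyl group of 20 only); methanesulfonyl azide, CS(=O)(=O)N=[N+]=[N-] (diazo nitrogens of 21)
Why: Detrifluoroacetylative diazo transfer (Regitz type): the only enolisable position, C6, is trifluoroacetylated, and the activated β-dicarbonyl takes the diazo group from the sulfonyl azide with loss of the trifluoroacetyl group.

Step 11
Reactants: 21 6-diazo-12,14-dimethoxy-5α-abieta-8,11,13-trien-7-one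
Product: 24 methyl 7-isopropyl-6,8-dimethoxy-1,1,4a-trimethyl-2,3,4,4a,9,9a-hexahydro-1H-fluorene-9-carboxylate (4aβ-CH3 and 9aα-H and 9α-CO2Me; ester on C6 in abietane numbering), via ketene 22 (not isolated), via 6β-ester 23 (not isolated)
Conditions: hν (Pyrex-filtered medium-pressure mercury lamp), MeOH, rt; then NaOMe (cat.), MeOH, 40 °C
Reagents that add atoms: methanol, CO
Why: Photochemical Wolff rearrangement: loss of N2 with 1,2-shift of the aryl carbon C8 from C7 to C6 contracts ring B to the five-membered ring and gives ketene 22, methanol adds to give mainly the 6β ester 23 (protonation from the open α face), and NaOMe equilibrates C6 to the more stable 6α ester trans to the C5–C4 bond, C5 and C10 being untouched.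

Step 12
Reactants: 24 the 6α methyl ester
Product: 25 7-isopropyl-6,8-dimethoxy-1,1,4a-trimethyl-2,3,4,4a,9,9a-hexahydro-1H-fluorene-9α-carbaldehyde (4aβ-CH3 and 9aα-H)
Conditions: i-Bu2AlH (1.1 equiv), CH2Cl2, −78 °C; aq. potassium sodium tartrate work-up
Reagents that add atoms: none
Why: Partial reduction with i-Bu2AlH at −78 °C stops at the aluminium hemiacetal, which gives the aldehyde on work-up, and C6 stays in its thermodynamic configuration.

Step 13
Reactants: 25 the dimethoxy aldehyde
Product: 26 6,8-dihydroxy-7-isopropyl-1,1,4a-trimethyl-2,3,4,4a,9,9a-hexahydro-1H-fluorene-9α-carbaldehyde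
Conditions: BBr3 (4 equiv), CH2Cl2, −78 to 0 °C; then H2O
Reagents that add atoms: none
Why: BBr3 cleaves both aryl methyl ethers by O-coordination and SN2 attack of bromide on methyl, while the aldehyde is only complexed and is released on aqueous work-up.

Step 14
Reactants: 26 the resorcinol aldehyde
Product: 27 6-hydroxy-7-isopropyl-1,1,4a-trimethyl-5,8-dioxo-2,3,4,4a,5,8,9,9a-octahydro-1H-fluorene-9α-carbaldehyde (12-hydroxy-11,14-quinone in abietane numbering)
Conditions: K2NO(SO3)2 (Fremy's salt, 2.5 equiv), KH2PO4, acetone/H2O, 0 °C to rt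
Reagents that add atoms: potassium nitrosodisulfonate, [K+].[K+].[O]N(S(=O)(=O)[O-])S(=O)(=O)[O-] (oxygen at C11)
Why: Teuber oxidation: the nitrosodisulfonate radical oxidises the C14 phenol, whose para position C11 is free, to the p-quinone, and the second hydroxyl group remains as the C12 enol of the hydroxyquinone.

Step 15
Reactants: 27 the hydroxyquinone aldehyde; 28 myrcene
Product: 29 target CNP0239256.1
Conditions: 28 (5 equiv), tris(6,6,7,7,8,8,8-heptafluoro-2,2-dimethyl-3,5-octanedionato)erbium, Er(fod)3 (0.3 equiv), CH2Cl2, rt, dark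
Reagents that add atoms: none
Why: Lewis-acid-promoted Diels–Alder reaction at C8=C9, the only quinone double bond without a donor substituent: the oxophilic lanthanide is expected to sit on the most basic carbonyl oxygen O14 (vinylogous acid, with the C7 formyl oxygen close by), which makes C9 the electrophilic terminus so that it bonds to the methylene on the substituted diene carbon of myrcene, and the diene comes from the α face, opposite the C20 and 4β methyl groups, which sets C8 and C9.

**Compound list**

1 | 1,3-dimethoxybenzene | COc1cccc(OC)c1 | starting material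
2 | acetone | CC(C)=O | starting material
3 | 2,6-dimethoxyphenyllithium | [Li]c1c(OC)cccc1OC | intermediate (not isolated)
4 | 2-(2,6-dimethoxyphenyl)propan-2-ol | CC(C)(O)c1c(OC)cccc1OC | intermediate
5 | 2-isopropyl-1,3-dimethoxybenzene | CC(C)c1c(OC)cccc1OC | intermediate
6 | 2-(3,5-dimethoxy-4-isopropylphenyl)-4,4,5,5-tetramethyl-1,3,2-dioxaborolane | CC(C)c1c(OC)cc(cc1OC)B1OC(C)(C)C(C)(C)O1 | intermediate (not isolated)
7 | 5-bromo-2-isopropyl-1,3-dimethoxybenzene | CC(C)c1c(OC)cc(Br)cc1OC | intermediate
8 | 2-methylpentan-3-one | CCC(=O)C(C)C | starting material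
9 | rac-2-(3,5-dimethoxy-4-isopropylphenyl)-4-methylpentan-3-one | CC(C)C(=O)C(C)c1cc(OC)c(C(C)C)c(OC)c1 | intermediate
10 | 1-chloro-3-iodopropane | ClCCCI | starting material
11 | (R)-7-chloro-4-(3,5-dimethoxy-4-isopropylphenyl)-2,4-dimethylheptan-3-one | CC(C)C(=O)[C@](C)(CCCCl)c1cc(OC)c(C(C)C)c(OC)c1 | intermediate (not isolated)
12 | (R)-2-(3,5-dimethoxy-4-isopropylphenyl)-2,6,6-trimethylcyclohexan-1-one | CC(C)c1c(OC)cc(cc1OC)[C@@]1(C)CCCC(C)(C)C1=O | intermediate
13 | ethoxyacetylene | CCOC#C | starting material
14 | (2R)-2-(3,5-dimethoxy-4-isopropylphenyl)-1-(ethoxyethynyl)-2,6,6-trimethylcyclohexan-1-ol (both C1 epimers) | CCOC#CC1(O)C(C)(C)CCC[C@]1(C)c1cc(OC)c(C(C)C)c(OC)c1 | intermediate (not isolated)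
15 | ethyl 2-[(2R)-2-(3,5-dimethoxy-4-isopropylphenyl)-2,6,6-trimethylcyclohexylidene]acetate (E/Z mixture) | CCOC(=O)C=C1C(C)(C)CCC[C@]1(C)c1cc(OC)c(C(C)C)c(OC)c1 | intermediate
16 | 2-[(2R)-2-(3,5-dimethoxy-4-isopropylphenyl)-2,6,6-trimethylcyclohexylidene]acetic acid (E/Z mixture) | OC(=O)C=C1C(C)(C)CCC[C@]1(C)c1cc(OC)c(C(C)C)c(OC)c1 | intermediate
17 | mixed anhydride of 16 with trifluoroacetic acid | O=C(OC(=O)C(F)(F)F)C=C1C(C)(C)CCC[C@]1(C)c1cc(OC)c(C(C)C)c(OC)c1 | intermediate (not isolated)
18 | 12,14-dimethoxyabieta-5,8,11,13-tetraen-7-one (10β-CH3, C10 as in 12) | O=C1C=C2C(C)(C)CCC[C@]2(C)c2cc(OC)c(C(C)C)c(OC)c12 | intermediate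
19 | 12,14-dimethoxy-5α-abieta-8,11,13-trien-7-one (5α-H, 10β-CH3, trans A/B) | O=C1C[C@H]2C(C)(C)CCC[C@]2(C)c2cc(OC)c(C(C)C)c(OC)c12 | intermediate
20 | 12,14-dimethoxy-6-(trifluoroacetyl)-5α-abieta-8,11,13-trien-7-one (C6 epimers, enolised) | O=C1C(C(=O)C(F)(F)F)[C@H]2C(C)(C)CCC[C@]2(C)c2cc(OC)c(C(C)C)c(OC)c12 | intermediate (not isolated)
21 | 6-diazo-12,14-dimethoxy-5α-abieta-8,11,13-trien-7-one | O=C1C(=[N+]=[N-])[C@H]2C(C)(C)CCC[C@]2(C)c2cc(OC)c(C(C)C)c(OC)c12 | intermediate
22 | 7-isopropyl-6,8-dimethoxy-1,1,4a-trimethyl-9-(oxomethylidene)-2,3,4,4a,9,9a-hexahydro-1H-fluorene (4aβ-CH3, 9aα-H; ketene) | O=C=C1[C@H]2C(C)(C)CCC[C@]2(C)c2cc(OC)c(C(C)C)c(OC)c12 | intermediate (not isolated)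
23 | methyl 7-isopropyl-6,8-dimethoxy-1,1,4a-trimethyl-2,3,4,4a,9,9a-hexahydro-1H-fluorene-9β-carboxylate (4aβ-CH3, 9aα-H; 6β ester in abietane numbering) | COC(=O)[C@H]1[C@H]2C(C)(C)CCC[C@]2(C)c2cc(OC)c(C(C)C)c(OC)c12 | intermediate (not isolated)
24 | methyl 7-isopropyl-6,8-dimethoxy-1,1,4a-trimethyl-2,3,4,4a,9,9a-hexahydro-1H-fluorene-9α-carboxylate (4aβ-CH3, 9aα-H; 6α ester in abietane numbering) | COC(=O)[C@@H]1[C@H]2C(C)(C)CCC[C@]2(C)c2cc(OC)c(C(C)C)c(OC)c12 | intermediate
25 | 7-isopropyl-6,8-dimethoxy-1,1,4a-trimethyl-2,3,4,4a,9,9a-hexahydro-1H-fluorene-9α-carbaldehyde (4aβ-CH3, 9aα-H) | O=C[C@@H]1[C@H]2C(C)(C)CCC[C@]2(C)c2cc(OC)c(C(C)C)c(OC)c12 | intermediate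
26 | 6,8-dihydroxy-7-isopropyl-1,1,4a-trimethyl-2,3,4,4a,9,9a-hexahydro-1H-fluorene-9α-carbaldehyde (4aβ-CH3, 9aα-H) | O=C[C@@H]1[C@H]2C(C)(C)CCC[C@]2(C)c2cc(O)c(C(C)C)c(O)c12 | intermediate
27 | 6-hydroxy-7-isopropyl-1,1,4a-trimethyl-5,8-dioxo-2,3,4,4a,5,8,9,9a-octahydro-1H-fluorene-9α-carbaldehyde (4aβ-CH3, 9aα-H) | O=C[C@@H]1[C@H]2C(C)(C)CCC[C@]2(C)C2=C1C(=O)C(C(C)C)=C(O)C2=O | intermediate
28 | myrcene (7-methyl-3-methyleneocta-1,6-diene) | CC(C)=CCCC(=C)C=C | starting material
29 | CNP0239256.1 (Diels–Alder adduct of 27 and 28 across C8=C9, ring D on the α face, homoprenyl-bearing alkene carbon next to the CH2 on C9) | CC(C)=CCCC1=CC[C@@]23C(=O)C(C(C)C)=C(O)C(=O)[C@]2(C1)[C@@]1(C)CCCC(C)(C)[C@@H]1[C@H]3C=O | target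

**Step count and risks**

Total step count: 15. Longest linear sequence: 15 steps (from 1,3-dimethoxybenzene).

Steps most likely to fail:

Step 5 (Proposed new method). What may go wrong: insufficient enantioface discrimination in the ion-pair alkylation of an acyclic, fully substituted enolate, slow alkylation by an unactivated halide, or O-alkylation during the ring closure. Fallback with known chemistry: it sets out from aryl bromide 7 and uses the palladium-catalysed enantioselective α-arylation of commercial 2,2,6-trimethylcyclohexanone (CC1CCCC(C)(C)C1=O) with 7 [Pd(OAc)2, a chiral bisphosphine such as DIFLUORPHOS or BINAP, NaOt-Bu, toluene, 60–80 °C]. The quaternary C10 centre then arises by formation of the C9–C10 bond, and the product is 12, where the route is rejoined. This fallback makes no compound outside the list (F0).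

Step 15. What may go wrong: the diene may add in the opposite orientation if the Lewis acid chelates O11/O12 instead of binding O14, it may attack the β face, or the formyl group may undergo an intramolecular carbonyl-ene reaction with the new ring D alkene. Fallback: it sets out from 27, which is O-methylated (Me3SiCHN2, MeOH/toluene) to 6-methoxy-7-isopropyl-1,1,4a-trimethyl-5,8-dioxo-2,3,4,4a,5,8,9,9a-octahydro-1H-fluorene-9α-carbaldehyde F1. A BF3·OEt2-promoted Diels–Alder reaction with 28 at −78 °C follows; a monodentate Lewis acid can bind only the vinylogous-ester carbonyl O14 of a 2-methoxy-p-quinone, the established way to direct the nucleophilic diene terminus to the carbon β to that carbonyl (C9). This gives the 12-O-methyl ether of the target F2. Mild hydrolysis of the vinylogous ester (LiOH, THF/H2O, 0 °C, then acidification) comes back to 29.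

Step 6. What may go wrong: slow addition to the doubly neopentyl carbonyl group, or a 1,2-shift of the electron-rich aryl group from C10 to the cationic C5 during the acid-mediated rearrangement. Fallback: it sets out from 12 and uses a Reformatsky addition (Zn, BrCH2CO2Et, THF, reflux; a small, non-basic zinc enolate) to give ethyl 2-[(2R)-2-(3,5-dimethoxy-4-isopropylphenyl)-1-hydroxy-2,6,6-trimethylcyclohexyl]acetate F3. Syn-elimination of water without a free cation (Burgess reagent, MeO2CN−SO2N+Et3, benzene, 50 °C) can remove only a C6 hydrogen and gives 15, where the route is rejoined.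

Further compounds
F0 | step 5 | none | none
F1 | step 15 | 6-methoxy-7-isopropyl-1,1,4a-trimethyl-5,8-dioxo-2,3,4,4a,5,8,9,9a-octahydro-1H-fluorene-9α-carbaldehyde (4aβ-CH3, 9aα-H) | O=C[C@@H]1[C@H]2C(C)(C)CCC[C@]2(C)C2=C1C(=O)C(C(C)C)=C(OC)C2=O
F2 | step 15 | 12-O-methyl ether of 29 | CC(C)=CCCC1=CC[C@@]23C(=O)C(C(C)C)=C(OC)C(=O)[C@]2(C1)[C@@]1(C)CCCC(C)(C)[C@@H]1[C@H]3C=O
F3 | step 6 | ethyl 2-[(2R)-2-(3,5-dimethoxy-4-isopropylphenyl)-1-hydroxy-2,6,6-trimethylcyclohexyl]acetate (both C1 epimers) | CCOC(=O)CC1(O)C(C)(C)CCC[C@]1(C)c1cc(OC)c(C(C)C)c(OC)c1
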